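**Plan**

Retrosynthesis: the two phenol masks and the O5-CH3 bond go first. Then the C5-O bond is cut, then O3-CH3, then O1-C2 and C3-O of ring C, then the C2-C3 bond (chalcone alkene), and last the C8a-O1 bond on ring A.
Enabling feature: C5 of ring A is peri to the C4 carbonyl of ring C, so the array O=C4-C4a-C5 can hold a metal in a five-membered chelate. C5-H is also the only C-H bond left on ring A.
Forward: ring A comes from acetosyringone 1 with the C6-OMe/C7-O/C8-OMe pattern in place and gains the future O1 by bromination and hydroxylation. Ring B arrives with 4-benzyloxybenzaldehyde 2 in an aldol condensation, and ring C closes by alkaline peroxide oxidation.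
After 3-O-methylation the benzyl ethers are exchanged for pivalates (pivaloyl chloride 3). The C5 oxygen is then installed by carbonyl-directed ruthenium catalysis and methylated, and the esters are removed.
Stereochemistry: the target has no stereocentre. The E alkene of the chalcone and the two transient centres of the dihydroflavonol are consumed when ring C becomes aromatic.

Key step: step 9

Remark: dihydroflavonol 8 is racemic and one enantiomer is drawn; its stereocentres do not reach the target.

**Route**

Step 1
Reactants: 1 acetosyringone (1-(4-hydroxy-3,5-dimethoxyphenyl)ethanone)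
Product: 4 1-(4-benzyloxy-3,5-dimethoxyphenyl)ethanone
Conditions: BnBr, K2CO3, DMF, 60 °C
Reagents that add atoms: benzyl bromide, BrCc1ccccc1
Why: Williamson etherification of the acidic para-acyl phenol with a primary benzylic bromide should go cleanly despite the two flanking methoxy groups, and the benzyl ether withstands the hydroxide and peroxide steps that follow.

Step 2
Reactants: 4 1-(4-benzyloxy-3,5-dimethoxyphenyl)ethanone
Product: 5 1-(4-benzyloxy-2-bromo-3,5-dimethoxyphenyl)ethanone
Conditions: NBS (1.0 equiv), MeCN, 0 °C to rt, dark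
Reagents that add atoms: N-bromosuccinimide, O=C1CCC(=O)N1Br
Why: Electrophilic aromatic bromination with NBS in acetonitrile should strike one of the two equivalent ring carbons that lie ortho to one methoxy group and para to the other, while the absence of acid, light and initiator holds back bromination at the acetyl methyl group and at the benzylic CH2.

Step 3
Reactants: 5 1-(4-benzyloxy-2-bromo-3,5-dimethoxyphenyl)ethanone
Product: 6 1-(4-benzyloxy-2-hydroxy-3,5-dimethoxyphenyl)ethanone
Conditions: Cu(acac)2 (5 mol %), N,N'-bis(4-hydroxy-2,6-dimethylphenyl)oxalamide (5 mol %), LiOH·H2O, DMSO/H2O, 80 °C; then 1 M HCl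
Reagents that add atoms: lithium hydroxide, [Li+].[OH-]
Why: Ullmann-type copper-catalysed hydroxylation is a general reaction of aryl bromides, the ortho acetyl group should assist activation of the C-Br bond, and the product is shielded from further reaction as its chelated phenoxide.

Step 4
Reactants: 6 1-(4-benzyloxy-2-hydroxy-3,5-dimethoxyphenyl)ethanone, 2 4-benzyloxybenzaldehyde
Product: 7 (E)-1-(4-benzyloxy-2-hydroxy-3,5-dimethoxyphenyl)-3-(4-benzyloxyphenyl)prop-2-en-1-one
Conditions: KOH, EtOH, rt; then 1 M HCl
Reagents that add atoms: none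
Why: Claisen-Schmidt aldol condensation of the methyl ketone enolate with a non-enolisable aldehyde, followed by E1cB loss of water, should give the conjugated chalcone as the thermodynamically preferred E alkene.

Step 5
Reactants: 7 (E)-1-(4-benzyloxy-2-hydroxy-3,5-dimethoxyphenyl)-3-(4-benzyloxyphenyl)prop-2-en-1-one
Product: 9 7-benzyloxy-2-(4-benzyloxyphenyl)-3-hydroxy-6,8-dimethoxychromen-4-one, via trans-dihydroflavonol 8 (not isolated)
Conditions: 30% aq. H2O2, NaOH, MeOH/THF, 0 °C to rt; then 1 M HCl
Reagents that add atoms: hydrogen peroxide, OO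
Why: In the Algar-Flynn-Oyamada oxidation the phenoxide adds to the β-carbon while the α-carbon takes oxygen from hydroperoxide (six-membered closure of ring C) to give racemic trans 8, whose two transient stereocentres are erased by further oxidation to the flavonol, and the hydrogen at C6' of the chalcone (later C5) keeps the competing aurone pathway closed.

Step 6
Reactants: 9 7-benzyloxy-2-(4-benzyloxyphenyl)-3-hydroxy-6,8-dimethoxychromen-4-one
Product: 10 7-benzyloxy-2-(4-benzyloxyphenyl)-3,6,8-trimethoxychromen-4-one
Conditions: MeI, K2CO3, DMF, rt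
Reagents that add atoms: iodomethane, CI
Why: Williamson O-methylation of the enolic 3-hydroxyl, the only acidic group in 9, is standard for flavonols.

Step 7
Reactants: 10 7-benzyloxy-2-(4-benzyloxyphenyl)-3,6,8-trimethoxychromen-4-one
Product: 11 7-hydroxy-2-(4-hydroxyphenyl)-3,6,8-trimethoxychromen-4-one
Conditions: H2 (1 atm), 10% Pd/C, THF/MeOH, rt
Reagents that add atoms: none
Why: Catalytic hydrogenolysis cleaves both benzyl aryl ethers at ambient pressure, conditions that leave the fully substituted C2-C3 double bond of the pyranone and the aryl methyl ethers untouched.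

Step 8
Reactants: 11 7-hydroxy-2-(4-hydroxyphenyl)-3,6,8-trimethoxychromen-4-one, 3 pivaloyl chloride
Product: 12 3,6,8-trimethoxy-7-pivaloyloxy-2-(4-pivaloyloxyphenyl)chromen-4-one
Conditions: PivCl (3 equiv), Et3N, DMAP (cat.), CH2Cl2, 0 °C to rt
Reagents that add atoms: pivaloyl chloride 3, CC(C)(C)C(=O)Cl
Why: DMAP-catalysed acylation through the acylpyridinium salt esterifies both phenols, the hindered one at C7 included, and replaces two strongly donating hydroxyl groups with acid-stable esters that make rings A and B harder to oxidise.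

Step 9
Reactants: 12 3,6,8-trimethoxy-7-pivaloyloxy-2-(4-pivaloyloxyphenyl)chromen-4-one
Product: 14 5-hydroxy-3,6,8-trimethoxy-7-pivaloyloxy-2-(4-pivaloyloxyphenyl)chromen-4-one, via C5 trifluoroacetate 13 (not isolated)
Conditions: [RuCl2(p-cymene)]2 (5 mol %), PhI(OCOCF3)2 (1.5 equiv, in portions), TFA/TFAA, 80 °C; then Me2S, 0 °C; then MeOH/H2O, NaHCO3, rt
Reagents that add atoms: [bis(trifluoroacetoxy)iodo]benzene, O=C(OI(OC(=O)C(F)(F)F)c1ccccc1)C(F)(F)F
Why: In TFA the chlorides of the precatalyst are exchanged for trifluoroacetate, the resulting electrophilic divalent ruthenium binds the C4 carbonyl oxygen of ring C, and carboxylate-assisted deprotonation of the peri C5-H gives a five-membered ruthenacycle (Ru, O, C4, C4a, C5). PhI(OCOCF3)2 raises the metal to the tetravalent state, C-O reductive elimination delivers trifluoroacetate 13 and returns divalent ruthenium, and mild solvolysis on work-up frees phenol 14. The closest known reaction type is the ruthenium-catalysed ketone-directed ortho C-H oxygenation of aryl ketones, which has already been carried over to C5 of chromones and flavones, so only the oxygen load of ring A is new. The step closes no ring of the product and creates no stereocentre. Site selectivity is required and is fixed by the substrate: C5-H is the only C-H bond on ring A, C3 carries a methoxy group, the ortho C-H bonds of ring B could be reached from the carbonyl only through a seven-membered chelate, and C5, ortho to the C6 and para to the C8 methoxy group, is electron-rich enough for electrophilic metalation despite its crowded setting. Chemoselectivity against electron-transfer oxidation by the trivalent iodine reagent rests on the two pivalates, on the protonated pyranone in TFA, on TFAA keeping the new oxygen capped as 13 (the free C5 phenol stands para to the C8 methoxy group and would be oxidised further), on slow addition of a small excess of oxidant and on its reductive quench with Me2S before any water is added.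

Step 10
Reactants: 14 5-hydroxy-3,6,8-trimethoxy-7-pivaloyloxy-2-(4-pivaloyloxyphenyl)chromen-4-one
Product: 15 3,5,6,8-tetramethoxy-7-pivaloyloxy-2-(4-pivaloyloxyphenyl)chromen-4-one
Conditions: Me2SO4, K2CO3 (anhydrous), acetone, reflux
Reagents that add atoms: dimethyl sulfate, COS(=O)(=O)OC
Why: Williamson-type O-methylation with dimethyl sulfate and dry K2CO3 in boiling acetone is the classical way to overcome the hydrogen bond of a 5-hydroxyflavone, and with no hydroxide or alkoxide present the bulky pivalates should stay in place so that O7 and O4' are not methylated.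

Step 11
Reactants: 15 3,5,6,8-tetramethoxy-7-pivaloyloxy-2-(4-pivaloyloxyphenyl)chromen-4-one
Product: 16 7-hydroxy-2-(4-hydroxyphenyl)-3,5,6,8-tetramethoxychromen-4-one (target)
Conditions: NaOMe (3 equiv), MeOH/THF, rt; then 1 M HCl
Reagents that add atoms: none
Why: Base-mediated transesterification with methoxide releases both phenoxides, which are good leaving groups because each is conjugated with the pyranone carbonyl, and the four methyl ethers and ring C are inert at room temperature.

**Compound list**

1 | acetosyringone | CC(=O)c1cc(OC)c(O)c(OC)c1 | starting material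
2 | 4-benzyloxybenzaldehyde | O=Cc1ccc(OCc2ccccc2)cc1 | starting material
3 | pivaloyl chloride | CC(C)(C)C(=O)Cl | starting material
4 | 1-(4-benzyloxy-3,5-dimethoxyphenyl)ethanone | CC(=O)c1cc(OC)c(OCc2ccccc2)c(OC)c1 | intermediate
5 | 1-(4-benzyloxy-2-bromo-3,5-dimethoxyphenyl)ethanone | CC(=O)c1cc(OC)c(OCc2ccccc2)c(OC)c1Br | intermediate
6 | 1-(4-benzyloxy-2-hydroxy-3,5-dimethoxyphenyl)ethanone | CC(=O)c1cc(OC)c(OCc2ccccc2)c(OC)c1O | intermediate
7 | (E)-1-(4-benzyloxy-2-hydroxy-3,5-dimethoxyphenyl)-3-(4-benzyloxyphenyl)prop-2-en-1-one | COc1cc(C(=O)/C=C/c2ccc(OCc3ccccc3)cc2)c(O)c(OC)c1OCc1ccccc1 | intermediate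
8 | trans-7-benzyloxy-2-(4-benzyloxyphenyl)-3-hydroxy-6,8-dimethoxy-2,3-dihydrochromen-4-one (racemic, 2R,3R enantiomer drawn; not isolated) | c1ccccc1COc1ccc(cc1)[C@@H]2[C@H](C(=O)c3cc(OC)c(OCc4ccccc4)c(OC)c3O2)O | intermediate
9 | 7-benzyloxy-2-(4-benzyloxyphenyl)-3-hydroxy-6,8-dimethoxychromen-4-one | COc1cc2c(=O)c(O)c(-c3ccc(OCc4ccccc4)cc3)oc2c(OC)c1OCc1ccccc1 | intermediate
10 | 7-benzyloxy-2-(4-benzyloxyphenyl)-3,6,8-trimethoxychromen-4-one | COc1cc2c(=O)c(OC)c(-c3ccc(OCc4ccccc4)cc3)oc2c(OC)c1OCc1ccccc1 | intermediate
11 | 7-hydroxy-2-(4-hydroxyphenyl)-3,6,8-trimethoxychromen-4-one | COc1cc2c(=O)c(OC)c(-c3ccc(O)cc3)oc2c(OC)c1O | intermediate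
12 | 3,6,8-trimethoxy-7-pivaloyloxy-2-(4-pivaloyloxyphenyl)chromen-4-one | COc1cc2c(=O)c(OC)c(-c3ccc(OC(=O)C(C)(C)C)cc3)oc2c(OC)c1OC(=O)C(C)(C)C | intermediate
13 | 3,6,8-trimethoxy-7-pivaloyloxy-2-(4-pivaloyloxyphenyl)-5-trifluoroacetoxychromen-4-one (not isolated) | COc1c(OC(=O)C(F)(F)F)c2c(=O)c(OC)c(-c3ccc(OC(=O)C(C)(C)C)cc3)oc2c(OC)c1OC(=O)C(C)(C)C | intermediate
14 | 5-hydroxy-3,6,8-trimethoxy-7-pivaloyloxy-2-(4-pivaloyloxyphenyl)chromen-4-one | COc1c(O)c2c(=O)c(OC)c(-c3ccc(OC(=O)C(C)(C)C)cc3)oc2c(OC)c1OC(=O)C(C)(C)C | intermediate
15 | 3,5,6,8-tetramethoxy-7-pivaloyloxy-2-(4-pivaloyloxyphenyl)chromen-4-one | COc1c(OC)c2c(=O)c(OC)c(-c3ccc(OC(=O)C(C)(C)C)cc3)oc2c(OC)c1OC(=O)C(C)(C)C | intermediate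
16 | 7-hydroxy-2-(4-hydroxyphenyl)-3,5,6,8-tetramethoxychromen-4-one | COc1c(O)c(OC)c2oc(-c3ccc(O)cc3)c(OC)c(=O)c2c1OC | target

Total step count: 11. Longest linear sequence: 11 steps (1 to 16).

**Steps most likely to fail**

1. Step 9. Several processes may erode the step.
   - The iodine reagent may oxidise the alkoxy-rich ring A by electron transfer.
   - The new phenol may be over-oxidised once it is uncapped.
   - Metalation may be sluggish, because the C-H bond is wedged between the carbonyl and the C6 methoxy group.
   - Ruthenium may be tied up unproductively by O,O-binding to the C4 carbonyl and the C3 methoxy group.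
   - The ester on ring B may direct oxygenation to that ring.

   The fallback sets out from 12 and returns at 16. Electrophilic bromination (NBS, MeCN, catalytic TFA, rt) should enter C5. It is the only open carbon of ring A, it is ortho and para to the two methoxy groups, and ring B is deactivated by its ester. This gives 5-bromo-3,6,8-trimethoxy-7-pivaloyloxy-2-(4-pivaloyloxyphenyl)chromen-4-one F1. Copper-mediated methoxylation (NaOMe, CuBr, DMF/MeOH, 110 °C; then 1 M HCl) is well known for bromoflavones and bromophenols. It then installs the C5 methoxy group and strips both pivalates in the same pot, giving target 16 directly.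

2. Step 3. Conversion may be limited by slow activation of a C-Br bond that carries two ortho substituents, by protodebromination, or by hydroxide-induced self-condensation of the methyl ketone at 80 °C. The fallback sets out from 5 and returns at 6. Miyaura borylation with a bulky biaryl phosphine and a mild base (B2pin2, Pd(OAc)2, SPhos, KOAc, dioxane, 90 °C) gives 1-[4-benzyloxy-3,5-dimethoxy-2-(4,4,5,5-tetramethyl-1,3,2-dioxaborolan-2-yl)phenyl]ethanone F2. Its C-B bond is then oxidised at room temperature (NaBO3·4H2O, THF/H2O) to phenol 6, with no hot hydroxide involved.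

3. Step 10. Alkylation of the hydrogen-bonded, flanked C5 hydroxyl is slow. This leaves time for loss or intermolecular transfer of the activated C7 pivalate, followed by methylation at the wrong oxygen. The fallback sets out from 14 and returns at 16.
   - Methanolysis (NaOMe, MeOH, rt; then HCl) gives 5,7-dihydroxy-2-(4-hydroxyphenyl)-3,6,8-trimethoxychromen-4-one F3.
   - Selective benzylation of the two non-chelated phenols (BnBr, 2.2 equiv, K2CO3, acetone, reflux) gives 7-benzyloxy-2-(4-benzyloxyphenyl)-5-hydroxy-3,6,8-trimethoxychromen-4-one F4.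
   - Forcing methylation (Me2SO4, K2CO3, acetone, prolonged reflux), now free of labile esters, gives 7-benzyloxy-2-(4-benzyloxyphenyl)-3,5,6,8-tetramethoxychromen-4-one F5.
   - Hydrogenolysis (H2, 10% Pd/C, THF/MeOH) gives target 16.

**Further compounds**

F1 | step 9 | 5-bromo-3,6,8-trimethoxy-7-pivaloyloxy-2-(4-pivaloyloxyphenyl)chromen-4-one | COc1c(Br)c2c(=O)c(OC)c(-c3ccc(OC(=O)C(C)(C)C)cc3)oc2c(OC)c1OC(=O)C(C)(C)C
F2 | step 3 | 1-[4-benzyloxy-3,5-dimethoxy-2-(4,4,5,5-tetramethyl-1,3,2-dioxaborolan-2-yl)phenyl]ethanone | CC(=O)c1cc(OC)c(OCc2ccccc2)c(OC)c1B1OC(C)(C)C(C)(C)O1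
F3 | step 10 | 5,7-dihydroxy-2-(4-hydroxyphenyl)-3,6,8-trimethoxychromen-4-one | COc1c(O)c2c(=O)c(OC)c(-c3ccc(O)cc3)oc2c(OC)c1O
F4 | step 10 | 7-benzyloxy-2-(4-benzyloxyphenyl)-5-hydroxy-3,6,8-trimethoxychromen-4-one | COc1c(O)c2c(=O)c(OC)c(-c3ccc(OCc4ccccc4)cc3)oc2c(OC)c1OCc1ccccc1
F5 | step 10 | 7-benzyloxy-2-(4-benzyloxyphenyl)-3,5,6,8-tetramethoxychromen-4-one | COc1c(OC)c2c(=O)c(OC)c(-c3ccc(OCc4ccccc4)cc3)oc2c(OC)c1OCc1ccccc1
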